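The route rests on a retro-[4+2] cut of the methylcyclohexene ring (C1'' bears flavanone C8, C2''=C3'' the methyl, C5'' the aryl, C6'' the aroyl group) into a 2'-hydroxychalcone and a (2S)-flavanone with a 3-methylbutadienyl group at C8. The feature exploited is the C2''=C3'' double bond flanked by C1'', allylic and benzylic to flavanone ring A with donor atoms O1 and O7, and the trans C5''/C6'' pair next to an ortho-hydroxyaryl ketone. A chiral boron chelate of that ketone drives an asynchronous endo cycloaddition in which the C6''–C1'' bond forms last and closes the ring, joining both halves and setting three stereocentres at once. The precursors are tri-O-silyl morachalcone A and a silyl-protected dienyl flavanone.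

Key step: step 15

Assumption: the antipodes of the two chiral ligands ((S)-MeO-F12-BIPHEP in step 6, (R)-VANOL in step 15) are assigned by analogy with related substrates; if a trial run shows the opposite sense, the other antipode is used with no other change. Abbreviations: TBS = tert-butyldimethylsilyl, TIPS = triisopropylsilyl, MOM = methoxymethyl.

Step 1
Reactants: 1 1-(2,4-dihydroxyphenyl)ethan-1-one
Product: 2 1-(2,4-dihydroxy-3-iodophenyl)ethan-1-one
Conditions: I2, HIO3, EtOH/H2O, rt to 40 °C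
Reagents that add atoms: iodine (II); iodic acid (O[I](=O)=O)
Why: Electrophilic aromatic iodination should go to C3, the position between the two hydroxyl groups that both of them activate, while iodic acid reoxidises iodide so that all iodine is used.

Step 2
Reactants: 2 1-(2,4-dihydroxy-3-iodophenyl)ethan-1-one
Product: 3 1-{2-hydroxy-3-iodo-4-[(triisopropylsilyl)oxy]phenyl}ethan-1-one
Conditions: TIPSCl (1.1 equiv), imidazole, DMF, 0 °C to rt
Reagents that add atoms: triisopropylsilyl chloride (CC(C)[Si](Cl)(C(C)C)C(C)C)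
Why: Silyl ether formation should occur only at the 4-hydroxyl because the 2-hydroxyl is locked in a hydrogen bond to the ketone.

Step 3
Reactants: 3 1-{2-hydroxy-3-iodo-4-[(triisopropylsilyl)oxy]phenyl}ethan-1-one
Product: 5 8-iodo-7-[(triisopropylsilyl)oxy]-4H-chromen-4-one, via enaminone 4 (not isolated)
Conditions: Me2NCH(OMe)2, toluene, 90 °C; then conc. HCl, CH2Cl2, rt
Reagents that add atoms: N,N-dimethylformamide dimethyl acetal (COC(OC)N(C)C)
Why: Condensation of the methyl ketone with the amide acetal gives the enaminone, and acid then triggers intramolecular oxa-Michael addition of the phenol with loss of dimethylamine (enaminone route to chromones), which the bulky silyl ether should survive.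

Step 4
Reactants: 6 4-bromobenzene-1,3-diol
Product: 7 1-bromo-2,4-bis[(tert-butyldimethylsilyl)oxy]benzene
Conditions: TBSCl (2.3 equiv), imidazole, DMF, rt
Reagents that add atoms: tert-butyldimethylsilyl chloride (CC(C)(C)[Si](C)(C)Cl)
Why: Standard silylation of both free phenols with imidazole as base and acyl-transfer-type activator.

Step 5
Reactants: 7 1-bromo-2,4-bis[(tert-butyldimethylsilyl)oxy]benzene
Product: 10 {2,4-bis[(tert-butyldimethylsilyl)oxy]phenyl}boronic acid, via aryllithium 8 (not isolated), via lithium aryltriisopropoxyborate 9 (not isolated)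
Conditions: B(OiPr)3 (1.5 equiv), THF/toluene, −78 °C, n-BuLi added slowly, to −20 °C; then aq. NH4Cl
Reagents that add atoms: triisopropyl borate (CC(C)OB(OC(C)C)OC(C)C); water (O)
Why: Bromine–lithium exchange in the presence of the borate traps the aryllithium at once as the ate complex, which should outrun ortho-silyl migration, and mild hydrolysis gives the boronic acid.

Step 6
Reactants: 5 8-iodo-7-[(triisopropylsilyl)oxy]-4H-chromen-4-one; 10 {2,4-bis[(tert-butyldimethylsilyl)oxy]phenyl}boronic acid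
Product: 11 (2S)-2-{2,4-bis[(tert-butyldimethylsilyl)oxy]phenyl}-8-iodo-7-[(triisopropylsilyl)oxy]-2,3-dihydro-4H-chromen-4-one
Conditions: [Rh(OH)(cod)]2 (3 mol %), (S)-MeO-F12-BIPHEP [(S)-6,6'-dimethoxy-2,2'-bis{bis(3,4,5-trifluorophenyl)phosphino}biphenyl, 6.6 mol %], 10 (2 equiv), toluene/H2O, 30 °C
Reagents that add atoms: none
Why: Rhodium-catalysed asymmetric 1,4-addition of an arylboronic acid to the chromone (Hayashi–Miyaura type) in which the electron-poor atropisomeric bisphosphine selects the enone face and so sets C2 as S, while the base-free medium should spare the silyl ethers, the C–I bond and the flavanone ring.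

Step 7
Reactants: 12 2-methylbut-1-en-3-yne
Product: 13 tributyl[(1E)-3-methylbuta-1,3-dien-1-yl]stannane
Conditions: Bu3SnH (1.1 equiv), AIBN (cat.), neat, 80 °C
Reagents that add atoms: tributyltin hydride (CCCC[SnH](CCCC)CCCC)
Why: Radical hydrostannation of the terminal alkyne places tin on the terminal carbon and equilibrates to the E vinylstannane under the reaction conditions.

Step 8
Reactants: 11 (2S)-2-{2,4-bis[(tert-butyldimethylsilyl)oxy]phenyl}-8-iodo-7-[(triisopropylsilyl)oxy]-2,3-dihydro-4H-chromen-4-one; 13 tributyl[(1E)-3-methylbuta-1,3-dien-1-yl]stannane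
Product: 14 (2S)-2-{2,4-bis[(tert-butyldimethylsilyl)oxy]phenyl}-8-[(1E)-3-methylbuta-1,3-dien-1-yl]-7-[(triisopropylsilyl)oxy]-2,3-dihydro-4H-chromen-4-one
Conditions: Pd2(dba)3 (5 mol %), AsPh3 (20 mol %), CuI (20 mol %), DMF, 50 °C, dark
Reagents that add atoms: none
Why: Stille coupling with retention of the E alkene geometry, in which CuI and the weakly bound arsine should speed up transmetalation at the doubly ortho-substituted iodide and the base-free conditions keep flavanone C2 from epimerising through ring opening.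

Step 9
Reactants: 1 1-(2,4-dihydroxyphenyl)ethan-1-one
Product: 15 1-[2,4-dihydroxy-3-(3-methylbut-2-en-1-yl)phenyl]ethan-1-one
Conditions: prenyl bromide, 10 % aq. KOH, 0 °C to rt
Reagents that add atoms: 1-bromo-3-methylbut-2-ene (CC(C)=CCBr)
Why: C-alkylation of the resorcinol-type phenoxide in water should favour carbon over oxygen attack at the doubly activated C3 position, with the O-alkylated and C5 isomers removed by chromatography.

Step 10
Reactants: 15 1-[2,4-dihydroxy-3-(3-methylbut-2-en-1-yl)phenyl]ethan-1-one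
Product: 16 1-[2-hydroxy-4-(methoxymethoxy)-3-(3-methylbut-2-en-1-yl)phenyl]ethan-1-one
Conditions: MOMCl (1.1 equiv), K2CO3, acetone, rt
Reagents that add atoms: chloromethyl methyl ether (COCCl)
Why: Williamson-type ether formation under weak base should occur only at the non-chelated 4-hydroxyl.

Step 11
Reactants: 17 2,4-dihydroxybenzaldehyde
Product: 18 2,4-bis(methoxymethoxy)benzaldehyde
Conditions: MOMCl (2.5 equiv), i-Pr2NEt, CH2Cl2, 0 °C to rt
Reagents that add atoms: chloromethyl methyl ether (COCCl)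
Why: Both phenols are converted to base-stable acetal ethers so that the aldehyde stays electrophilic in the following base-mediated condensation.

Step 12
Reactants: 16 1-[2-hydroxy-4-(methoxymethoxy)-3-(3-methylbut-2-en-1-yl)phenyl]ethan-1-one; 18 2,4-bis(methoxymethoxy)benzaldehyde
Product: 20 (2E)-3-[2,4-bis(methoxymethoxy)phenyl]-1-[2-hydroxy-4-(methoxymethoxy)-3-(3-methylbut-2-en-1-yl)phenyl]prop-2-en-1-one, via aldol adduct 19 (not isolated)
Conditions: KOH, EtOH/H2O, rt
Reagents that add atoms: none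
Why: Claisen–Schmidt condensation, in which aldol addition of the ketone enolate to the non-enolisable aldehyde is followed by E1cB dehydration to the conjugated E enone.

Step 13
Reactants: 20 (2E)-3-[2,4-bis(methoxymethoxy)phenyl]-1-[2-hydroxy-4-(methoxymethoxy)-3-(3-methylbut-2-en-1-yl)phenyl]prop-2-en-1-one
Product: 21 (2E)-1-[2,4-dihydroxy-3-(3-methylbut-2-en-1-yl)phenyl]-3-(2,4-dihydroxyphenyl)prop-2-en-1-one (morachalcone A)
Conditions: 3 M aq. HCl, MeOH, 50 °C, short reaction time
Reagents that add atoms: none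
Why: Acid-catalysed transacetalisation of the three methoxymethyl ethers to methanol, kept short and mild so that the prenyl group should not cyclise onto a neighbouring phenol.

Step 14
Reactants: 21 (2E)-1-[2,4-dihydroxy-3-(3-methylbut-2-en-1-yl)phenyl]-3-(2,4-dihydroxyphenyl)prop-2-en-1-one
Product: 22 (2E)-3-{2,4-bis[(tert-butyldimethylsilyl)oxy]phenyl}-1-{4-[(tert-butyldimethylsilyl)oxy]-2-hydroxy-3-(3-methylbut-2-en-1-yl)phenyl}prop-2-en-1-one
Conditions: TBSCl (3.3 equiv), imidazole, CH2Cl2/DMF, 0 °C to rt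
Reagents that add atoms: tert-butyldimethylsilyl chloride (CC(C)(C)[Si](C)(C)Cl)
Why: Silylation of the three free phenols, the 2'-hydroxyl being left free by its strong hydrogen bond to the ketone so that it can serve as the handle for boron in the next step.

Step 15
Reactants: 22 (2E)-3-{2,4-bis[(tert-butyldimethylsilyl)oxy]phenyl}-1-{4-[(tert-butyldimethylsilyl)oxy]-2-hydroxy-3-(3-methylbut-2-en-1-yl)phenyl}prop-2-en-1-one; 14 (2S)-2-{2,4-bis[(tert-butyldimethylsilyl)oxy]phenyl}-8-[(1E)-3-methylbuta-1,3-dien-1-yl]-7-[(triisopropylsilyl)oxy]-2,3-dihydro-4H-chromen-4-one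
Product: 25 (2S)-2-{2,4-bis[(tert-butyldimethylsilyl)oxy]phenyl}-8-[(1S,5S,6R)-5-{2,4-bis[(tert-butyldimethylsilyl)oxy]phenyl}-6-{4-[(tert-butyldimethylsilyl)oxy]-2-hydroxy-3-(3-methylbut-2-en-1-yl)benzoyl}-3-methylcyclohex-2-en-1-yl]-7-[(triisopropylsilyl)oxy]-2,3-dihydro-4H-chromen-4-one, via boron chelate of chalcone 23 (not isolated), via boron chelate of adduct 24 (not isolated)
Conditions: (R)-VANOL (1.2 equiv), BH3·THF (1.2 equiv), AcOH (1.2 equiv), THF, rt; then 22; then 14 (1.5 equiv), rt; aqueous work-up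
Reagents that add atoms: none
Why: Ligand exchange puts the 2'-phenoxide of 22 on boron and the ketone oxygen coordinates, so the enone becomes a rigid, electron-poor chelate 23 that should undergo a strongly asynchronous endo [4+2] cycloaddition with the electron-rich diene 14: the unsubstituted diene CH2 terminus bonds first to the chalcone β-carbon (C4''–C5''), and the developing boron enolate carbon then bonds to the aryl-stabilised allylic terminus, forming the C6''–C1'' bond that closes the ring. The closest known reaction type is the chiral biaryl-diol/boron-promoted asymmetric Diels–Alder reaction of 2'-hydroxychalcones with 1-aryl-3-methylbutadienes. The cyclohexene ring is closed by an intermolecular, suprafacial [4+2] annulation with "ortho" regiochemistry, the second bond completing a six-membered ring within the polarised transition structure. The trans relation C5''/C6'' follows from the E enone, the cis relation C6''/C1'' from the endo approach of the E diene (chelated aroyl group under the diene aryl), and the absolute configuration (1''S,5''S,6''R) from the (R)-VANOL wall that shields one face of the chelated enone. The step needs chemo-, regio-, endo and facial selectivity: only the chelated enone is activated, the regiochemistry is fixed by the polarisation of both partners (donor oxygens O1 and O7 on the diene aryl, boron-bound carbonyl), the endo mode is favoured by secondary overlap in the compact chelate, and the facial sense is reagent-controlled because the flavanone stereocentre is remote. Any exo isomer is to be removed by chromatography.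

Step 16
Reactants: 25 the hexasilyl endo adduct of step 15
Product: 26 (2S)-8-[(1S,5S,6R)-6-[2,4-dihydroxy-3-(3-methylbut-2-en-1-yl)benzoyl]-5-(2,4-dihydroxyphenyl)-3-methylcyclohex-2-en-1-yl]-2-(2,4-dihydroxyphenyl)-7-hydroxy-2,3-dihydro-4H-chromen-4-one (target)
Conditions: TBAF (8 equiv), AcOH (8 equiv), THF, 0 °C to rt
Reagents that add atoms: none
Why: Fluoride cleaves all six aryl silyl ethers, and buffering with acetic acid keeps the medium near neutral so that flavanone C2 should not epimerise by ring opening and neither prenyl cyclisation nor ketalisation of the ketone should occur.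

Compound list
1 | 1-(2,4-dihydroxyphenyl)ethan-1-one | CC(=O)c1ccc(O)cc1O | starting material
2 | 1-(2,4-dihydroxy-3-iodophenyl)ethan-1-one | CC(=O)c1ccc(O)c(I)c1O | intermediate
3 | 1-{2-hydroxy-3-iodo-4-[(triisopropylsilyl)oxy]phenyl}ethan-1-one | CC(=O)c1ccc(O[Si](C(C)C)(C(C)C)C(C)C)c(I)c1O | intermediate
4 | (2E)-3-(dimethylamino)-1-{2-hydroxy-3-iodo-4-[(triisopropylsilyl)oxy]phenyl}prop-2-en-1-one | CN(C)/C=C/C(=O)c1ccc(O[Si](C(C)C)(C(C)C)C(C)C)c(I)c1O | intermediate (not isolated)
5 | 8-iodo-7-[(triisopropylsilyl)oxy]-4H-chromen-4-one | CC(C)[Si](Oc1ccc2c(=O)ccoc2c1I)(C(C)C)C(C)C | intermediate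
6 | 4-bromobenzene-1,3-diol | Oc1ccc(Br)c(O)c1 | starting material
7 | 1-bromo-2,4-bis[(tert-butyldimethylsilyl)oxy]benzene | CC(C)(C)[Si](C)(C)Oc1ccc(Br)c(O[Si](C)(C)C(C)(C)C)c1 | intermediate
8 | {2,4-bis[(tert-butyldimethylsilyl)oxy]phenyl}lithium | [Li]c1ccc(O[Si](C)(C)C(C)(C)C)cc1O[Si](C)(C)C(C)(C)C | intermediate (not isolated)
9 | lithium {2,4-bis[(tert-butyldimethylsilyl)oxy]phenyl}tri(propan-2-yloxy)borate | [Li+].CC(C)O[B-](OC(C)C)(OC(C)C)c1ccc(O[Si](C)(C)C(C)(C)C)cc1O[Si](C)(C)C(C)(C)C | intermediate (not isolated)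
10 | {2,4-bis[(tert-butyldimethylsilyl)oxy]phenyl}boronic acid | OB(O)c1ccc(O[Si](C)(C)C(C)(C)C)cc1O[Si](C)(C)C(C)(C)C | intermediate
11 | (2S)-2-{2,4-bis[(tert-butyldimethylsilyl)oxy]phenyl}-8-iodo-7-[(triisopropylsilyl)oxy]-2,3-dihydro-4H-chromen-4-one | CC(C)[Si](Oc1ccc2c(c1I)O[C@H](c1ccc(O[Si](C)(C)C(C)(C)C)cc1O[Si](C)(C)C(C)(C)C)CC2=O)(C(C)C)C(C)C | intermediate
12 | 2-methylbut-1-en-3-yne | C#CC(C)=C | starting material
13 | tributyl[(1E)-3-methylbuta-1,3-dien-1-yl]stannane | CCCC[Sn](CCCC)(CCCC)/C=C/C(C)=C | intermediate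
14 | (2S)-2-{2,4-bis[(tert-butyldimethylsilyl)oxy]phenyl}-8-[(1E)-3-methylbuta-1,3-dien-1-yl]-7-[(triisopropylsilyl)oxy]-2,3-dihydro-4H-chromen-4-one | C=C(C)/C=C/c1c(O[Si](C(C)C)(C(C)C)C(C)C)ccc2c1O[C@H](c1ccc(O[Si](C)(C)C(C)(C)C)cc1O[Si](C)(C)C(C)(C)C)CC2=O | intermediate
15 | 1-[2,4-dihydroxy-3-(3-methylbut-2-en-1-yl)phenyl]ethan-1-one | CC(=O)c1ccc(O)c(CC=C(C)C)c1O | intermediate
16 | 1-[2-hydroxy-4-(methoxymethoxy)-3-(3-methylbut-2-en-1-yl)phenyl]ethan-1-one | CC(=O)c1ccc(OCOC)c(CC=C(C)C)c1O | intermediate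
17 | 2,4-dihydroxybenzaldehyde | O=Cc1ccc(O)cc1O | starting material
18 | 2,4-bis(methoxymethoxy)benzaldehyde | COCOc1ccc(C=O)c(OCOC)c1 | intermediate
19 | 3-[2,4-bis(methoxymethoxy)phenyl]-3-hydroxy-1-[2-hydroxy-4-(methoxymethoxy)-3-(3-methylbut-2-en-1-yl)phenyl]propan-1-one (racemic aldol adduct) | COCOc1ccc(C(O)CC(=O)c2ccc(OCOC)c(CC=C(C)C)c2O)c(OCOC)c1 | intermediate (not isolated)
20 | (2E)-3-[2,4-bis(methoxymethoxy)phenyl]-1-[2-hydroxy-4-(methoxymethoxy)-3-(3-methylbut-2-en-1-yl)phenyl]prop-2-en-1-one | COCOc1ccc(/C=C/C(=O)c2ccc(OCOC)c(CC=C(C)C)c2O)c(OCOC)c1 | intermediate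
21 | (2E)-1-[2,4-dihydroxy-3-(3-methylbut-2-en-1-yl)phenyl]-3-(2,4-dihydroxyphenyl)prop-2-en-1-one (morachalcone A) | CC(C)=CCc1c(O)ccc(C(=O)/C=C/c2ccc(O)cc2O)c1O | intermediate
22 | (2E)-3-{2,4-bis[(tert-butyldimethylsilyl)oxy]phenyl}-1-{4-[(tert-butyldimethylsilyl)oxy]-2-hydroxy-3-(3-methylbut-2-en-1-yl)phenyl}prop-2-en-1-one | CC(C)=CCc1c(O[Si](C)(C)C(C)(C)C)ccc(C(=O)/C=C/c2ccc(O[Si](C)(C)C(C)(C)C)cc2O[Si](C)(C)C(C)(C)C)c1O | intermediate
23 | boron chelate of chalcone 22: boron bonded to the 2'-phenoxide oxygen of 22 and to both naphtholate oxygens of (R)-3,3'-diphenyl-2,2'-bi-1-naphthol [(R)-VANOL], ketone oxygen coordinated to boron (coordination and R axis not encoded in the SMILES) | CC(C)=CCc1c(O[Si](C)(C)C(C)(C)C)ccc(C(=O)/C=C/c2ccc(O[Si](C)(C)C(C)(C)C)cc2O[Si](C)(C)C(C)(C)C)c1OB3Oc4c(c(-c5ccccc5)cc5ccccc45)-c4c(O3)c5ccccc5cc4-c4ccccc4 | intermediate (not isolated)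
24 | boron chelate of adduct 25: as 23, with the 2-hydroxyaryl ketone of 25 in place of that of 22 (coordination and R axis not encoded in the SMILES) | CC(C)=CCc1c(O[Si](C)(C)C(C)(C)C)ccc(C(=O)[C@H]2[C@@H](c3c(O[Si](C(C)C)(C(C)C)C(C)C)ccc4c3O[C@H](c3ccc(O[Si](C)(C)C(C)(C)C)cc3O[Si](C)(C)C(C)(C)C)CC4=O)C=C(C)C[C@@H]2c2ccc(O[Si](C)(C)C(C)(C)C)cc2O[Si](C)(C)C(C)(C)C)c1OB5Oc6c(c(-c7ccccc7)cc7ccccc67)-c6c(O5)c7ccccc7cc6-c6ccccc6 | intermediate (not isolated)
25 | (2S)-2-{2,4-bis[(tert-butyldimethylsilyl)oxy]phenyl}-8-[(1S,5S,6R)-5-{2,4-bis[(tert-butyldimethylsilyl)oxy]phenyl}-6-{4-[(tert-butyldimethylsilyl)oxy]-2-hydroxy-3-(3-methylbut-2-en-1-yl)benzoyl}-3-methylcyclohex-2-en-1-yl]-7-[(triisopropylsilyl)oxy]-2,3-dihydro-4H-chromen-4-one | CC(C)=CCc1c(O[Si](C)(C)C(C)(C)C)ccc(C(=O)[C@H]2[C@@H](c3c(O[Si](C(C)C)(C(C)C)C(C)C)ccc4c3O[C@H](c3ccc(O[Si](C)(C)C(C)(C)C)cc3O[Si](C)(C)C(C)(C)C)CC4=O)C=C(C)C[C@@H]2c2ccc(O[Si](C)(C)C(C)(C)C)cc2O[Si](C)(C)C(C)(C)C)c1O | intermediate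
26 | (2S)-8-[(1S,5S,6R)-6-[2,4-dihydroxy-3-(3-methylbut-2-en-1-yl)benzoyl]-5-(2,4-dihydroxyphenyl)-3-methylcyclohex-2-en-1-yl]-2-(2,4-dihydroxyphenyl)-7-hydroxy-2,3-dihydro-4H-chromen-4-one | CC(C)=CCc1c(O)ccc(C(=O)[C@H]2[C@@H](c3c(O)ccc4c3O[C@H](c3ccc(O)cc3O)CC4=O)C=C(C)C[C@@H]2c2ccc(O)cc2O)c1O | target

Total step count: 16.
Longest linear sequence: 7 steps (steps 1, 2, 3, 6, 8, 15, 16; the chalcone branch, steps 9, 10, 12, 13, 14, 15, 16, is equally long).

Steps most likely to fail

1. Step 15 (key cycloaddition). The two bulky, electron-rich partners may combine slowly, so that diene oligomerisation competes. The heavily silylated, stereogenic flavanone next to the diene may also erode endo/exo and facial discrimination (mismatched pairing). Fallback: the ring is closed before the flavanone stereocentre exists. It sets out from chromone 5 and chalcone 22. Stille coupling of 5 with stannane 13 (conditions of step 8) should give the flat, achiral 8-[(1E)-3-methylbuta-1,3-dien-1-yl]-7-[(triisopropylsilyl)oxy]-4H-chromen-4-one F1. Chelate 23, made from 22 as in step 15, should then add F1 in the same endo sense to give the boron chelate of the chromone adduct F2. Aqueous work-up releases the chromone adduct F3. Rhodium-catalysed asymmetric 1,4-addition of boronic acid 10 to the chromone ring of F3 (conditions of step 6) should then set C2 under catalyst control, and the route is rejoined at 25.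

2. Step 6 (asymmetric 1,4-addition). Transmetalation and insertion of the ortho-silyloxy arylboronic acid may be slow, so that protodeboronation takes over. Rhodium may also insert into the C–I bond, or the product may ring-open. Fallback: the stereocentre is obtained by resolution instead of catalysis. It sets out from ketone 3 and aldehyde 17. Silylation of 17 (TBSCl, imidazole, DMF) gives 2,4-bis[(tert-butyldimethylsilyl)oxy]benzaldehyde F4. The dilithio species of 3 (LiHMDS, 2.2 equiv, THF, −78 °C; aq. NH4Cl) adds to F4 to give the racemic β-hydroxy ketone F5. Mitsunobu cyclodehydration (PPh3, DIAD, THF, 0 °C) closes the pyranone ring to the racemic flavanone F6. Preparative chromatography on a chiral stationary phase should deliver the (2S) enantiomer, which is 11. The unwanted enantiomer is racemised with DBU through the ring-opened chalcone and resubmitted.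

3. Step 8 (Stille coupling). Oxidative addition and transmetalation at the iodide flanked by two oxygen substituents may be slow, so that protodestannylation, homocoupling and oligomerisation of the dienylstannane compete. Fallback: the diene is built in two stages. It sets out from iodide 11. Heck reaction with 2-methylbut-3-en-2-ol (Pd(OAc)2, n-Bu4NCl, NaHCO3, DMF, 70 °C) should give the E tertiary allylic alcohol F7. Dehydration through the mesylate (MsCl, Et3N, CH2Cl2, 0 °C to rt) should give the diene, and the route is rejoined at 14.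

Further compounds
F1 | step 15 | 8-[(1E)-3-methylbuta-1,3-dien-1-yl]-7-[(triisopropylsilyl)oxy]-4H-chromen-4-one | C=C(C)/C=C/c1c(O[Si](C(C)C)(C(C)C)C(C)C)ccc2c(=O)ccoc12
F2 | step 15 | boron chelate of the chromone adduct F3 with (R)-VANOL (coordination and R axis not encoded) | CC(C)=CCc1c(O[Si](C)(C)C(C)(C)C)ccc(C(=O)[C@H]2[C@@H](c3c(O[Si](C(C)C)(C(C)C)C(C)C)ccc4c(=O)ccoc34)C=C(C)C[C@@H]2c2ccc(O[Si](C)(C)C(C)(C)C)cc2O[Si](C)(C)C(C)(C)C)c1OB5Oc6c(c(-c7ccccc7)cc7ccccc67)-c6c(O5)c7ccccc7cc6-c6ccccc6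
F3 | step 15 | 8-[(1S,5S,6R)-5-{2,4-bis[(tert-butyldimethylsilyl)oxy]phenyl}-6-{4-[(tert-butyldimethylsilyl)oxy]-2-hydroxy-3-(3-methylbut-2-en-1-yl)benzoyl}-3-methylcyclohex-2-en-1-yl]-7-[(triisopropylsilyl)oxy]-4H-chromen-4-one | CC(C)=CCc1c(O[Si](C)(C)C(C)(C)C)ccc(C(=O)[C@H]2[C@@H](c3c(O[Si](C(C)C)(C(C)C)C(C)C)ccc4c(=O)ccoc34)C=C(C)C[C@@H]2c2ccc(O[Si](C)(C)C(C)(C)C)cc2O[Si](C)(C)C(C)(C)C)c1O
F4 | step 6 | 2,4-bis[(tert-butyldimethylsilyl)oxy]benzaldehyde | CC(C)(C)[Si](C)(C)Oc1ccc(C=O)c(O[Si](C)(C)C(C)(C)C)c1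
F5 | step 6 | 3-{2,4-bis[(tert-butyldimethylsilyl)oxy]phenyl}-3-hydroxy-1-{2-hydroxy-3-iodo-4-[(triisopropylsilyl)oxy]phenyl}propan-1-one (racemic) | CC(C)[Si](Oc1ccc(C(=O)CC(O)c2ccc(O[Si](C)(C)C(C)(C)C)cc2O[Si](C)(C)C(C)(C)C)c(O)c1I)(C(C)C)C(C)C
F6 | step 6 | 2-{2,4-bis[(tert-butyldimethylsilyl)oxy]phenyl}-8-iodo-7-[(triisopropylsilyl)oxy]-2,3-dihydro-4H-chromen-4-one (racemic) | CC(C)[Si](Oc1ccc2c(c1I)OC(c1ccc(O[Si](C)(C)C(C)(C)C)cc1O[Si](C)(C)C(C)(C)C)CC2=O)(C(C)C)C(C)C
F7 | step 8 | (2S)-2-{2,4-bis[(tert-butyldimethylsilyl)oxy]phenyl}-8-[(1E)-3-hydroxy-3-methylbut-1-en-1-yl]-7-[(triisopropylsilyl)oxy]-2,3-dihydro-4H-chromen-4-one | CC(C)(O)/C=C/c1c(O[Si](C(C)C)(C(C)C)C(C)C)ccc2c1O[C@H](c1ccc(O[Si](C)(C)C(C)(C)C)cc1O[Si](C)(C)C(C)(C)C)CC2=O
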